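**Retrosynthetic overview**

1. Target 10 ⇐ deacetylation, benzylic oxidation of C4 and Markovnikov hydration of the side-chain alkene ⇐ chroman-6-ol 6, which already holds ring A with its bromine, ring B with O1, and the C2 stereocentre.
2. Ring B of 6 ⇐ acid-induced ring expansion (1,2-shift of C4 from C8a to C4a) of the 1-oxaspiro[4.5]decadienone 5 ⇐ oxidative dearomatising closure of the O1–C8a bond on the para-alkylphenol 4.
3. Phenol 4 ⇐ (R)-linalool 1 (all ten side-chain carbons and the C2 carbinol stereocentre) + 2-bromo-4-iodophenol 2, by hydroboration and B-alkyl Suzuki–Miyaura coupling.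
4. Enabling feature: on ring A, O1 (on C8a) is para to the C6 hydroxyl and C4 sits on the neighbouring C4a. Such a hydroquinone monoether with an ortho carbon branch is the dienone–phenol product of a para-quinol spiroether, so the C6 phenol can direct O1 to the ipso carbon of the chain, which then moves over by one position.
5. Ring order: benzene ring A bought; spiro-oxolane ring closed through O1–C8a; expanded to six-membered ring B; C4 carbonyl added last.

Key step: step 2

Assumption: (R)-(−)-linalool of high enantiomeric purity is taken as the commercial source of C2; no step makes or breaks a bond at this carbon, so the target can be no purer than this starting material.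

**Step 1**
Reactants: 1 (R)-(−)-linalool; 2 2-bromo-4-iodophenol
Product: 4 2-bromo-4-[(3R)-3-hydroxy-3,7-dimethyloct-6-en-1-yl]phenol, via B-alkyl-9-BBN adduct 3 (not isolated)
Conditions: 9-BBN (2.2 equiv), THF, 0 °C → rt; then aq. NaOH, 2, PdCl2(dppf) (5 mol%), THF/DMF, 50 °C
Reagents that add atoms: none
Why: 9-BBN should hydroborate only the monosubstituted vinyl group at its terminal carbon (the trisubstituted alkene is inert at room temperature), and the primary alkylborane should then undergo B-alkyl Suzuki–Miyaura coupling at the C–I bond of 2, which adds oxidatively far faster than C–Br, with the carbinol stereocentre untouched.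

**Step 2**
Reactants: 4 2-bromo-4-[(3R)-3-hydroxy-3,7-dimethyloct-6-en-1-yl]phenol
Product: 6 (2R)-7-bromo-2-methyl-2-(4-methylpent-3-en-1-yl)-3,4-dihydro-2H-chromen-6-ol, via spirodienone 5 (not isolated)
Conditions: PhI(OAc)2 (1.0 equiv), CF3CH2OH, −20 °C; volatiles removed (toluene chase), same flask; BF3·OEt2 (1.5 equiv), CH2Cl2, −78 → −20 °C
Reagents that add atoms: none
Why: Ligand exchange of the phenol on PhI(OAc)2 and loss of PhI should make ring A a phenoxenium-type electrophile whose para carbon (the future C8a) is attacked by the tertiary hydroxyl (the future O1), closing the spiro-oxolane ring of 5 in a 5-exo-trig mode, which is the hypervalent-iodine oxidative dearomatising spiroetherification of para-(3-hydroxyalkyl)phenols. BF3 should then activate the dienone carbonyl so that the CH2 group (C4) undergoes a 1,2-shift from the spiro carbon to the neighbouring ring CH and loss of a proton rearomatises; this dienone–phenol ring expansion of 1-oxaspiro[4.5]decadienones to chroman-6-ols is the closest known reaction type and turns the five-membered spiro ring into six-membered ring B without breaking the new O1–C8a bond. The only new stereocentre, the spiro carbon of 5, should form as a mixture of epimers and is erased on aromatisation, while C2 keeps the configuration of linalool because no bond to it is made or broken. Carbon and not oxygen should migrate because O1 stabilises the migration origin as an oxocarbenium ion. The selectivity needed is migration to the ring CH remote from bromine (7-bromo and not 5-bromo chroman), which the bromine should secure by inductively destabilising positive charge on its adjacent carbon and by crowding that terminus. One equivalent of oxidant is consumed and the acetic acid removed before the Lewis acid is added, so that the oxidisable hydroquinone monoether 6 never meets trivalent iodine and the side-chain alkene never meets a strong protic acid.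

**Step 3**
Reactants: 6 (2R)-7-bromo-2-methyl-2-(4-methylpent-3-en-1-yl)-3,4-dihydro-2H-chromen-6-ol
Product: 7 (2R)-7-bromo-2-methyl-2-(4-methylpent-3-en-1-yl)-3,4-dihydro-2H-chromen-6-yl acetate
Conditions: Ac2O, pyridine, DMAP (cat.), CH2Cl2, 0 °C → rt
Reagents that add atoms: acetic anhydride, CC(=O)OC(C)=O
Why: DMAP-catalysed O-acetylation of the only hydroxyl should mask the electron-rich hydroquinone monoether against the radical and chromium oxidants of steps 4 and 5.

**Step 4**
Reactants: 7 (2R)-7-bromo-2-methyl-2-(4-methylpent-3-en-1-yl)-3,4-dihydro-2H-chromen-6-yl acetate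
Product: 8 (2R)-7-bromo-2-(4-hydroxy-4-methylpentyl)-2-methyl-3,4-dihydro-2H-chromen-6-yl acetate
Conditions: Co(acac)2 (20 mol%), PhSiH3 (2.5 equiv), O2 (1 atm), THF/i-PrOH, rt
Reagents that add atoms: dioxygen, O=O
Why: In this Mukaiyama hydration, hydrogen-atom transfer from a cobalt hydride to the only alkene should give the tertiary radical, which is trapped by O2 and reduced to the Markovnikov tertiary alcohol, while aryl bromide, acetate and chroman are inert.

**Step 5**
Reactants: 8 (2R)-7-bromo-2-(4-hydroxy-4-methylpentyl)-2-methyl-3,4-dihydro-2H-chromen-6-yl acetate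
Product: 9 (2R)-7-bromo-2-(4-hydroxy-4-methylpentyl)-2-methyl-4-oxo-3,4-dihydro-2H-chromen-6-yl acetate
Conditions: CrO3 (10 mol%), H5IO6 (3 equiv), MeCN, 0 °C → rt
Reagents that add atoms: periodic acid, OI(=O)(O)(O)(O)O
Why: In this catalytic CrO3/periodic acid benzylic oxidation, C4 is the only benzylic C–H position (C2 is quaternary), so the methylene should go to the ketone, while the tertiary alcohol cannot be oxidised and the acetate keeps ring A from quinone formation.

**Step 6**
Reactants: 9 (2R)-7-bromo-2-(4-hydroxy-4-methylpentyl)-2-methyl-4-oxo-3,4-dihydro-2H-chromen-6-yl acetate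
Product: 10 (2R)-7-bromo-6-hydroxy-2-(4-hydroxy-4-methylpentyl)-2-methyl-2,3-dihydro-4H-chromen-4-one
Conditions: K2CO3 (0.2 equiv), MeOH, 0 °C, short contact
Reagents that add atoms: none
Why: Base-catalysed methanolysis (Zemplén-type transesterification) of the aryl acetate should be much faster than any retro-oxa-Michael opening of the 2,2-disubstituted chromanone, so C2 is not scrambled.

**Compound list**

1 | (R)-(−)-linalool, (3R)-3,7-dimethylocta-1,6-dien-3-ol | C=C[C@](C)(O)CCC=C(C)C | starting material
2 | 2-bromo-4-iodophenol | Oc1ccc(I)cc1Br | starting material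
3 | (3S)-1-(9-borabicyclo[3.3.1]nonan-9-yl)-3,7-dimethyloct-6-en-3-ol (same spatial arrangement as 1; the descriptor changes only because boron ranks below carbon) | CC(C)=CCC[C@@](C)(O)CCB1C2CCCC1CCC2 | intermediate (not isolated)
4 | 2-bromo-4-[(3R)-3-hydroxy-3,7-dimethyloct-6-en-1-yl]phenol | CC(C)=CCC[C@@](C)(O)CCc1ccc(O)c(Br)c1 | intermediate
5 | (2R)-7-bromo-2-methyl-2-(4-methylpent-3-en-1-yl)-1-oxaspiro[4.5]deca-6,9-dien-8-one, both epimers at the spiro carbon | CC(C)=CCC[C@]1(C)CCC2(C=CC(=O)C(Br)=C2)O1 | intermediate (not isolated)
6 | (2R)-7-bromo-2-methyl-2-(4-methylpent-3-en-1-yl)-3,4-dihydro-2H-chromen-6-ol | CC(C)=CCC[C@]1(C)CCc2cc(O)c(Br)cc2O1 | intermediate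
7 | (2R)-7-bromo-2-methyl-2-(4-methylpent-3-en-1-yl)-3,4-dihydro-2H-chromen-6-yl acetate | CC(C)=CCC[C@]1(C)CCc2cc(OC(C)=O)c(Br)cc2O1 | intermediate
8 | (2R)-7-bromo-2-(4-hydroxy-4-methylpentyl)-2-methyl-3,4-dihydro-2H-chromen-6-yl acetate | CC(C)(O)CCC[C@]1(C)CCc2cc(OC(C)=O)c(Br)cc2O1 | intermediate
9 | (2R)-7-bromo-2-(4-hydroxy-4-methylpentyl)-2-methyl-4-oxo-3,4-dihydro-2H-chromen-6-yl acetate | CC(C)(O)CCC[C@]1(C)CC(=O)c2cc(OC(C)=O)c(Br)cc2O1 | intermediate
10 | (2R)-7-bromo-6-hydroxy-2-(4-hydroxy-4-methylpentyl)-2-methyl-2,3-dihydro-4H-chromen-4-one | CC(C)(O)CCC[C@]1(C)CC(=O)c2cc(O)c(Br)cc2O1 | target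

Total step count: 6
Longest linear sequence: 6 steps (1 → 10)

**Steps most likely to fail**

Step 2. The 1,2-shift may lose regiocontrol and run partly toward the bromine-flanked ring carbon. The Lewis acid may also ionise the tertiary C2–O1 bond or protonate the side-chain alkene. The fallback sets out from organoborane 3 and comes back at chroman 6, and it fixes the substitution pattern through the building block. Borane 3 would be coupled (PdCl2(dppf), aq. NaOH, THF/DMF, 50 °C) with commercial 1-bromo-4-iodo-2,5-dimethoxybenzene, in which both ring oxygens and the bromine already stand where C8a, C6 and C7 need them. This should give (3R)-1-(4-bromo-2,5-dimethoxyphenyl)-3,7-dimethyloct-6-en-3-ol F1. Oxidative demethylation with (NH4)2Ce(NO3)6 in aqueous MeCN at 0 °C should give 2-bromo-5-[(3R)-3-hydroxy-3,7-dimethyloct-6-en-1-yl]cyclohexa-2,5-diene-1,4-dione F2. Reduction with aqueous Na2S2O4 should give 2-bromo-5-[(3R)-3-hydroxy-3,7-dimethyloct-6-en-1-yl]benzene-1,4-diol F3. Acid-catalysed cyclodehydration (TsOH cat., benzene, 50 °C) is the ring closure known for chromanols of the vitamin E type, in which the carbinol oxygen attacks the ring carbon, so it again forms the O1–C8a bond and leaves the carbinol carbon's configuration intact. It should return 6 as a single regioisomer. The enantiomeric purity of 6 would be checked at this point, since competing ionisation of the tertiary alcohol would erode it.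

Step 5. The oxidation may stall on the deactivated ring, attack ring A, or dehydrate the tertiary alcohol under the acidic oxidant. The fallback sets out from 8 and comes back at 9, replacing direct C–H oxidation by halogenation, solvolysis and alcohol oxidation. Radical bromination (NBS, AIBN, PhCF3, 80 °C) at C4, the only benzylic position, should give (2R)-4,7-dibromo-2-(4-hydroxy-4-methylpentyl)-2-methyl-3,4-dihydro-2H-chromen-6-yl acetate F4 as both C4 epimers. Silver-assisted solvolysis (AgNO3, acetone/H2O, rt) should give (2R)-7-bromo-4-hydroxy-2-(4-hydroxy-4-methylpentyl)-2-methyl-3,4-dihydro-2H-chromen-6-yl acetate F5. Dess–Martin oxidation of this secondary benzylic alcohol, which leaves the tertiary alcohol alone, should give 9.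

Step 1. Oxidative addition may compete at the C–Br bond, or the free phenoxide and the borinate of the tertiary alcohol may slow transmetalation. The fallback sets out from 1 and 2 and comes back at 4, forming the aryl–carbon bond without boron. A Heck reaction under ligand-free phase-transfer conditions (Pd(OAc)2, n-Bu4NCl, NaHCO3, DMF, 60 °C) between the vinyl group of 1 and the C–I bond of 2 should give 2-bromo-4-[(1E,3R)-3-hydroxy-3,7-dimethylocta-1,6-dien-1-yl]phenol F6; a tertiary allylic alcohol cannot collapse to a ketone, so the styrene is retained. Diimide (2-nitrobenzenesulfonyl hydrazide, Et3N, CH2Cl2, rt) reduces the disubstituted styrenyl double bond well before the trisubstituted one and leaves C–Br alone, so it should give 4.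

**Further compounds**

F1 | step 2 | (3R)-1-(4-bromo-2,5-dimethoxyphenyl)-3,7-dimethyloct-6-en-3-ol | CC(C)=CCC[C@@](C)(O)CCc1cc(OC)c(Br)cc1OC
F2 | step 2 | 2-bromo-5-[(3R)-3-hydroxy-3,7-dimethyloct-6-en-1-yl]cyclohexa-2,5-diene-1,4-dione | CC(C)=CCC[C@@](C)(O)CCC1=CC(=O)C(Br)=CC1=O
F3 | step 2 | 2-bromo-5-[(3R)-3-hydroxy-3,7-dimethyloct-6-en-1-yl]benzene-1,4-diol | CC(C)=CCC[C@@](C)(O)CCc1cc(O)c(Br)cc1O
F4 | step 5 | (2R)-4,7-dibromo-2-(4-hydroxy-4-methylpentyl)-2-methyl-3,4-dihydro-2H-chromen-6-yl acetate, both C4 epimers | CC(C)(O)CCC[C@]1(C)CC(Br)c2cc(OC(C)=O)c(Br)cc2O1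
F5 | step 5 | (2R)-7-bromo-4-hydroxy-2-(4-hydroxy-4-methylpentyl)-2-methyl-3,4-dihydro-2H-chromen-6-yl acetate, both C4 epimers | CC(C)(O)CCC[C@]1(C)CC(O)c2cc(OC(C)=O)c(Br)cc2O1
F6 | step 1 | 2-bromo-4-[(1E,3R)-3-hydroxy-3,7-dimethylocta-1,6-dien-1-yl]phenol | CC(C)=CCC[C@@](C)(O)/C=C/c1ccc(O)c(Br)c1
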